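The benzene ring is cut at C1–C6 and C2–C3, so that the whole C1(ester)–C2(OH)–C3(O) triad is read from an acyclic chain. Photolysis of a 2-diazo-3-oxo-4,6-dienoate triggers a Wolff shift of the dienyl group to the diazo carbon, and the resulting ester-substituted dienylketene closes by 6π electrocyclization, delivering the ring, the C2 phenol and the C3 ether in one operation. The precursor is the 16-methylheptadecyl ester of (4E,6E)-2-diazo-7-methoxy-3-oxohepta-4,6-dienoic acid, assembled from the diazoacetoacetate and (E)-3-methoxyacrolein. The feature exploited is the contiguous C1 carboxyl, C2 hydroxyl, C3 oxygen pattern on an otherwise unsubstituted benzene ring (C4–C6 are CH).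

Key step: step 4

Remark: 16-methylheptadecan-1-ol (2) is taken to be available as the single iso-branched isomer and not as a technical mixture of branched alcohols; the target has no stereocenter, so only alkene geometry has to be controlled.

Step 1
Reactants: 1 tert-butyl acetoacetate; 2 16-methylheptadecan-1-ol
Product: 4 16-methylheptadecyl 3-oxobutanoate, via acetylketene 3 (not isolated)
Conditions: toluene, 110 °C, t-BuOH distilled off
Reagents that add atoms: none
Why: Thermal acetoacetylation (transesterification through an acylketene): the tert-butyl ester loses tert-butanol on heating to give acetylketene 3, which the primary alcohol captures irreversibly.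

Step 2
Reactants: 4 16-methylheptadecyl 3-oxobutanoate; 5 4-acetamidobenzenesulfonyl azide
Product: 6 16-methylheptadecyl 2-diazo-3-oxobutanoate
Conditions: Et3N, MeCN/CH2Cl2, 0 → 20 °C
Reagents that add atoms: 4-acetamidobenzenesulfonyl azide (5), CC(=O)Nc1ccc(cc1)S(=O)(=O)N=[N+]=[N-]
Why: Regitz diazo transfer: the ammonium enolate of the β-keto ester attacks the terminal nitrogen of the sulfonyl azide and the adduct collapses to the 2-diazo-1,3-dicarbonyl compound and the sulfonamide, the saturated ester chain being inert.

Step 3
Reactants: 6 16-methylheptadecyl 2-diazo-3-oxobutanoate; 7 (E)-3-methoxyacrolein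
Product: 11 16-methylheptadecyl (4E,6E)-2-diazo-7-methoxy-3-oxohepta-4,6-dienoate, via lithium enolate 8 (not isolated), via lithium aldolate 9 (not isolated), via allylic mesylate 10 (not isolated)
Conditions: LiN(SiMe3)2, THF, −78 °C; 7, −78 °C; MsCl, then DBU, −78 → 0 °C; NaHCO3 work-up
Reagents that add atoms: none
Why: Aldol condensation in one flask: with C2 blocked by the diazo group only the C4 lithium enolate 8 can form, it adds to the aldehyde carbon of the vinylogous ester 7, and mesylation of the aldolate followed by E1cB elimination through the ketone enolate should give the conjugated, thermodynamically preferred 4E alkene with the 6E enol ether carried through, the acid-labile allylic alcohol never meeting acid or silica.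

Step 4
Reactants: 11 16-methylheptadecyl (4E,6E)-2-diazo-7-methoxy-3-oxohepta-4,6-dienoate
Product: 15 16-methylheptadecyl 2-hydroxy-3-methoxybenzoate, via (3E)-dienylketene 12 (not isolated), via (3Z)-dienylketene 13 (not isolated), via cyclohexa-2,4-dienone 14 (not isolated)
Conditions: hν (350–365 nm, Pyrex), dry degassed ClCH2CH2Cl (0.005 M), 20 °C; then 80 °C, dark
Reagents that add atoms: none
Why: Proposed new method: excitation of the 2-diazo-1,3-dicarbonyl unit expels N2 with a concerted 1,2-shift of the dienyl group from the ketone carbon to the diazo carbon (new bond ring C1–C6), which gives the ester-substituted dienylketene 12, and the same light equilibrates its C3=C4 alkene to the Z isomer 13. The closest known reaction types are the photochemical Wolff rearrangement of 2-diazo-3-oxo esters and α-diazo enones to acyl- and vinylketenes and the closure of dienylketenes to phenols in Danheiser-type benzannulations; what is untested is their combination on an open-chain diazo dienone. The benzene ring is closed by a thermal disrotatory 6π electrocyclization of 13 that joins the ketene carbon to the methoxy-bearing diene terminus (new bond ring C2–C3) and gives dienone 14, which enolizes to the phenol, at the latest during the final period at 80 °C. No stereocenter results, because the only sp3 ring carbon of 14 is lost on aromatization. Migration of the dienyl group in preference to the alkoxy group is needed and should follow from the higher migratory aptitude of the ketone substituent in diazo keto esters, and the Z geometry is needed and should be reachable because the methoxy donor and the ester acceptor make the triene a push–pull chromophore that absorbs and isomerizes at the irradiation wavelength. High dilution in a dry, degassed, non-nucleophilic solvent should keep the electrophilic ketene from dimerizing or adding a nucleophile before it closes.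

Step 5
Reactants: 15 16-methylheptadecyl 2-hydroxy-3-methoxybenzoate
Product: 16 Gentiside D (16-methylheptadecyl 2,3-dihydroxybenzoate)
Conditions: BBr3, CH2Cl2, −78 → 0 °C; then H2O
Reagents that add atoms: none
Why: Lewis-acid cleavage of an aryl methyl ether: BBr3 binds the phenol and the neighbouring ether oxygen as a borate, bromide removes the methyl group by SN2, which at low temperature should be much faster than attack on the primary alkyl ester, and water hydrolyzes the aryl borate to the catechol.

Compound list
1 | tert-butyl acetoacetate | CC(=O)CC(=O)OC(C)(C)C | starting material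
2 | 16-methylheptadecan-1-ol | CC(C)CCCCCCCCCCCCCCCO | starting material
3 | acetylketene | CC(=O)C=C=O | intermediate
4 | 16-methylheptadecyl 3-oxobutanoate | CC(C)CCCCCCCCCCCCCCCOC(=O)CC(C)=O | intermediate
5 | 4-acetamidobenzenesulfonyl azide | CC(=O)Nc1ccc(cc1)S(=O)(=O)N=[N+]=[N-] | starting material
6 | 16-methylheptadecyl 2-diazo-3-oxobutanoate | CC(C)CCCCCCCCCCCCCCCOC(=O)C(=[N+]=[N-])C(C)=O | intermediate
7 | (E)-3-methoxyacrolein | CO/C=C/C=O | starting material
8 | lithium enolate of 6 (lithium 3-diazo-4-(16-methylheptadecyloxy)-4-oxobut-1-en-2-olate) | CC(C)CCCCCCCCCCCCCCCOC(=O)C(=[N+]=[N-])C(=C)[O-].[Li+] | intermediate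
9 | lithium alkoxide of 16-methylheptadecyl (6E)-2-diazo-5-hydroxy-7-methoxy-3-oxohept-6-enoate (racemic at C5) | CC(C)CCCCCCCCCCCCCCCOC(=O)C(=[N+]=[N-])C(=O)CC([O-])/C=C/OC.[Li+] | intermediate
10 | 16-methylheptadecyl (6E)-2-diazo-7-methoxy-5-(methylsulfonyloxy)-3-oxohept-6-enoate (racemic at C5) | CC(C)CCCCCCCCCCCCCCCOC(=O)C(=[N+]=[N-])C(=O)CC(OS(C)(=O)=O)/C=C/OC | intermediate
11 | 16-methylheptadecyl (4E,6E)-2-diazo-7-methoxy-3-oxohepta-4,6-dienoate | CC(C)CCCCCCCCCCCCCCCOC(=O)C(=[N+]=[N-])C(=O)/C=C/C=C/OC | intermediate
12 | 16-methylheptadecyl (3E,5E)-6-methoxy-2-(oxomethylidene)hexa-3,5-dienoate | CC(C)CCCCCCCCCCCCCCCOC(=O)C(=C=O)/C=C/C=C/OC | intermediate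
13 | 16-methylheptadecyl (3Z,5E)-6-methoxy-2-(oxomethylidene)hexa-3,5-dienoate | CC(C)CCCCCCCCCCCCCCCOC(=O)C(=C=O)/C=C\C=C\OC | intermediate
14 | 16-methylheptadecyl 5-methoxy-6-oxocyclohexa-1,3-diene-1-carboxylate (racemic at C5) | CC(C)CCCCCCCCCCCCCCCOC(=O)C1=CC=CC(OC)C1=O | intermediate
15 | 16-methylheptadecyl 2-hydroxy-3-methoxybenzoate | CC(C)CCCCCCCCCCCCCCCOC(=O)c1cccc(OC)c1O | intermediate
16 | Gentiside D (16-methylheptadecyl 2,3-dihydroxybenzoate) | CC(C)CCCCCCCCCCCCCCCOC(=O)c1cccc(O)c1O | target

Total step count: 5. Longest linear sequence: 5 steps (1 and 2 to 16).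

Steps most likely to fail

Step 4. The E-to-Z isomerization of the ketene may lag behind its bimolecular loss (dimerization, or addition of the phenol already formed), and part of the excited diazo compound may react as a free carbene with the solvent instead of rearranging. The fallback gives up the annulation and uses known ester chemistry. It sets out from 2, which is converted with MsCl and Et3N in CH2Cl2 at 0 °C into 16-methylheptadecyl methanesulfonate F1. This alkylates the carboxylate of commercial 2-hydroxy-3-methoxybenzoic acid (KHCO3, DMF, 70 °C); the hydrogen-bonded phenol should not be deprotonated by bicarbonate, so the ester forms selectively. The route is rejoined at 15.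

Step 3. The aldol addition to the conjugatively stabilized aldehyde may revert before the aldolate is trapped. The enolate may also add to the β-carbon of the vinylogous ester with loss of methoxide, or the diazo ester may erode under the basic one-pot sequence. The fallback installs the diazo group last and uses a harder, more basic nucleophile. It sets out from 4, whose dianion (NaH, then n-BuLi, THF, 0 °C) should add through C4 to 7 at −78 °C to give, after work-up at pH 7, 16-methylheptadecyl (6E)-5-hydroxy-7-methoxy-3-oxohept-6-enoate F2 (racemic). MsCl and Et3N in CH2Cl2 at 0 °C convert this into 16-methylheptadecyl (6E)-7-methoxy-5-(methylsulfonyloxy)-3-oxohept-6-enoate F3 (not isolated), and DBU eliminates it to 16-methylheptadecyl (4E,6E)-7-methoxy-3-oxohepta-4,6-dienoate F4. Regitz diazo transfer from 5 (Et3N, MeCN, 0 → 20 °C) then returns to the route at 11.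

Step 5. The Lewis acid may open the long-chain ester (alkyl–oxygen or acyl–oxygen scission) in competition with O-demethylation, or demethylation may stall at the chelated borate. The fallback replaces Lewis-acid cleavage by oxidative demethylation under near-neutral conditions. It sets out from 15, whose guaiacol unit is oxidized with 2-iodoxybenzoic acid in DMF at 20 °C (alternatively NaIO4 in aqueous AcOH), with loss of methanol, to the ortho-quinone 16-methylheptadecyl 5,6-dioxocyclohexa-1,3-diene-1-carboxylate F5. Without isolation this is reduced with aqueous Na2S2O4 to the catechol, so the route is rejoined at 16.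

Further compounds
F1 | step 4 | 16-methylheptadecyl methanesulfonate | CC(C)CCCCCCCCCCCCCCCOS(C)(=O)=O
F2 | step 3 | 16-methylheptadecyl (6E)-5-hydroxy-7-methoxy-3-oxohept-6-enoate (racemic at C5) | CC(C)CCCCCCCCCCCCCCCOC(=O)CC(=O)CC(O)/C=C/OC
F3 | step 3 | 16-methylheptadecyl (6E)-7-methoxy-5-(methylsulfonyloxy)-3-oxohept-6-enoate (racemic at C5) | CC(C)CCCCCCCCCCCCCCCOC(=O)CC(=O)CC(OS(C)(=O)=O)/C=C/OC
F4 | step 3 | 16-methylheptadecyl (4E,6E)-7-methoxy-3-oxohepta-4,6-dienoate | CC(C)CCCCCCCCCCCCCCCOC(=O)CC(=O)/C=C/C=C/OC
F5 | step 5 | 16-methylheptadecyl 5,6-dioxocyclohexa-1,3-diene-1-carboxylate | CC(C)CCCCCCCCCCCCCCCOC(=O)C1=CC=CC(=O)C1=O
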